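## Retrosynthetic overview
1. Rings A/B (cyclopentene + dihydropyran) and stereocentres C5 and C9 are bought as genipin (1). Everything else is built on its C10 and its C7=C8 olefin.
2. Last disconnection, ring D: the C8–O(lactone) bond. It is made by a light-driven, Se-catalysed aerobic allylic lactonisation that also moves C7=C8 to C6=C7.
3. C11–C12: syn-hydrocarboxylation of an aryl alkyne, which fixes the (E)-benzylidene.
4. C10–C11 and C1–O–C10 (ring C) form together. The C10 aldehyde and C1 lactol give a bridged oxocarbenium ion, which is alkynylated on its convex face.
5. Ring order: A/B (bought) → C (oxolane acetal) → D (spiro-lactone).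

Assumption: iridoid numbering is used throughout. C1 is the acetal CH, C3=C4 the enol ether, C5/C9 the ring fusion, C8 the spiro carbon, C10 the oxolane CH, C11=C13 the benzylidene and C12 the lactone C=O. "β/convex" means the face carrying H-5 and H-9.

## Route

**Step 1**
Reactants: 1, genipin
Product: 2, 10-oxogenipin (the C10 CH2OH becomes a conjugated CHO; C1 lactol, C5 and C9 unchanged)
Conditions: activated MnO2 (15 equiv), CH2Cl2, rt
Reagents that add atoms: none
Why: Chemoselective MnO2 oxidation of an allylic alcohol; only the primary allylic C10–OH reacts, the lactol, enol ether and ester are inert at rt, and no stereocentre is touched.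

**Step 2**
Reactants: 3, 4-iodophenyl acetate; 4, (trimethylsilyl)acetylene
Product: 5, 4-[(trimethylsilyl)ethynyl]phenyl acetate
Conditions: PdCl2(PPh3)2 (2 mol %), CuI (4 mol %), Et3N, THF, rt
Reagents that add atoms: (trimethylsilyl)acetylene (4), C#C[Si](C)(C)C
Why: Sonogashira coupling of an aryl iodide at rt; the phenyl acetate tolerates Et3N, and the TMS group is kept because it is the leaving group in Step 3.

**Step 3**
Reactants: 2, 10-oxogenipin; 5, 4-[(trimethylsilyl)ethynyl]phenyl acetate
Product: 6, exo-10-[(4-acetoxyphenyl)ethynyl]-1,10-anhydrogenipin. This is a tricyclic bridged acetal with a new C1–O–C10 oxolane and C7=C8 retained. H-5, H-9 and the alkynyl group lie on the convex face and H-10 is endo.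
Conditions: BF3·OEt2 (1.5 equiv), 4 Å MS, CH2Cl2, −78 → −30 °C
Reagents that add atoms: 5, CC(=O)Oc1ccc(cc1)C#C[Si](C)(C)C (TMS is lost)
Why: Lewis-acid C-glycosidation-type alkynylation with an alkynylsilane: BF3 closes C1–OH onto the enal and ionises the C10 lactol to a bridged, vinyl-conjugated oxocarbenium ion (C1 can bridge only with its oxygen on the α face, which fixes C1), the weakly nucleophilic silane reacts only with this cation and attacks C10 from the open convex face (the H-9 side), and loss of TMS sets C10.

**Step 4**
Reactants: 6; 7, carbon dioxide
Product: 8, (E)-3-(4-acetoxyphenyl)-2-(1,10-anhydrogenipin-10-exo-yl)acrylic acid (aryl cis to C10, H-13 cis to CO2H)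
Conditions: NiCl2·glyme (10 mol %), bathocuproine (12 mol %), Mn, t-BuOH, CO2 (1 atm), DMF, 50–60 °C; then aq. citric acid
Reagents that add atoms: carbon dioxide (7), O=C=O
Why: Ni-catalysed reductive hydrocarboxylation of an internal aryl alkyne: oxidative cyclisation of Ni(0), alkyne and CO2 puts the aryl-bearing carbon next to Ni and forms C11–C12 at the alkyl-bearing carbon, and protonolysis of the nickelalactone with retention is a net syn H/CO2H addition, giving the E geometry of the target without touching any stereocentre.

**Step 5**
Reactants: 8
Product: 9, 3-O-acetylprismatomerin (target)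
Conditions: (PhSe)2 (10 mol %), 2,4,6-tris(4-methoxyphenyl)pyrylium BF4 (5 mol %), air, MeCN, 465 nm LEDs, rt
Reagents that add atoms: none (O2 only removes 2 H)
Why: Proposed new method: photo-aerobic selenium-π-acid dehydrogenative spirolactonisation of a trisubstituted ring olefin; the excited pyrylium oxidises (PhSe)2 to a PhSe+ equivalent that adds reversibly to the most electron-rich olefin, C7=C8; only the α-face seleniranium can be opened, because the carboxyl hangs from the exo (β) C10 substituent directly above C8 and the oxolane must stay cis-fused, so 5-exo, Markovnikov, anti attack places C8–O on the β face (cis to H-9) and PhSe on C7α, which sets the spiro centre; photo-oxidation then turns the selenide into a leaving group and, since C8 has no H, elimination can only take H-6, giving C6=C7 and returning the catalyst with O2 as terminal oxidant; the closest known chemistry is photo-aerobic Se-catalysed lactonisation of simple acyclic alkenoic acids and classical phenylselenolactonisation/selenoxide elimination, neither shown for a fully substituted spiro C–O centre on a caged iridoid acetal or with a cinnamic-type acid.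

## Compound list
1 | genipin, methyl (1R,4aS,7aS)-1-hydroxy-7-(hydroxymethyl)-1,4a,5,7a-tetrahydrocyclopenta[c]pyran-4-carboxylate | COC(=O)C1=CO[C@H]([C@H]2[C@@H]1CC=C2CO)O | starting material
2 | 10-oxogenipin | COC(=O)C1=CO[C@H]([C@H]2[C@@H]1CC=C2C=O)O | intermediate
3 | 4-iodophenyl acetate | CC(=O)Oc1ccc(I)cc1 | starting material
4 | (trimethylsilyl)acetylene | C#C[Si](C)(C)C | starting material
5 | 4-[(trimethylsilyl)ethynyl]phenyl acetate | CC(=O)Oc1ccc(cc1)C#C[Si](C)(C)C | intermediate
6 | exo-10-[(4-acetoxyphenyl)ethynyl]-1,10-anhydrogenipin | COC(=O)C1=CO[C@@H]2O[C@@H](C#Cc3ccc(OC(C)=O)cc3)C4=CC[C@H]1[C@H]24 | intermediate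
7 | carbon dioxide | O=C=O | starting material
8 | (E)-3-(4-acetoxyphenyl)-2-(1,10-anhydrogenipin-10-exo-yl)acrylic acid | COC(=O)C1=CO[C@@H]2O[C@@H](/C(=C\c3ccc(OC(C)=O)cc3)C(=O)O)C4=CC[C@H]1[C@H]24 | intermediate
9 | 3-O-acetylprismatomerin | COC(=O)C1=CO[C@@H]2O[C@H]3/C(=C\c4ccc(OC(C)=O)cc4)C(=O)O[C@]34C=C[C@H]1[C@H]24 | target

## Step count and risks
Total steps: 5. Longest linear sequence: 4 (1 → 2 → 6 → 8 → 9).

Steps most likely to fail:

1. **Step 5 (the new step).**
   - Risks: unproductive selenium chemistry, some E/Z leakage of the cinnamic unit under blue light, and oxidation at the activated C10–H or the product's bis-allylic C5–H.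
   - Fallback (known chemistry, different mechanism): Schenck ene photooxygenation of 8 (TPP, O2, visible light, CH2Cl2, 0 °C). Singlet oxygen attacks the convex face and abstracts H-6β, giving the C8β hydroperoxide with C6=C7. PPh3 reduction and carbodiimide lactonisation of the hydroxy acid then give 9, with the C8 oxygen coming from O2 instead of the carboxyl group.

2. **Step 3.**
   - Risks: attack of the silane at C1 or C7, and Lewis-acid re-ionisation that epimerises C10.
   - Fallback: separate the two events. Add the alkyne as a metal acetylide to the open enal 2 under near-neutral conditions, using either Zn(OTf)2/Et3N with desilylated 5 or CrCl2 with the derived 1-bromoalkyne. Then close ring C by a separate mild acid transacetalisation and separate the C10 epimers. The endo epimer cannot lactonise, so it cannot contaminate 9.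

3. **Step 4.**
   - Risks: regiochemistry of nickelalactone formation next to the bulky, oxygenated C10, and propargylic C–O cleavage by Ni(0).
   - Fallback: change the order and the C1 source. First run the Schenck ene/reduction on 6 to the C8 tertiary allylic alcohol. Then close ring D by Pd-catalysed cyclocarbonylation (CO) of this homopropargylic alcohol. The tether enforces 5-exo regiochemistry, and syn acyl-palladation followed by protonolysis gives the same E-benzylidene.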